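## Analysis of the target

The target is a daucane-type sesquiterpenoid ester on a bicyclo[5.3.0]decane (hydroazulene) core: a cyclopentane (C5, C6, C7, C8, C9) fused along C5–C6 to a cycloheptenone (C2, C3, C4, C5, C6, C10, C11). The numbering used throughout is: C2=C3 the enone alkene with a methyl group on C2, C4 the secondary carbinol, C5 the ring-fusion CH, C6 the methyl-bearing quaternary carbon, C9 the carbon carrying the isopropyl group and the 4-hydroxybenzoate, C10 the ring methylene, C11 the ketone. The four stereocentres are contiguous (4S,5S,6R,9R). H-5 and the C6 methyl are trans (trans ring fusion), the C9 acyloxy group lies on the face of the C6 methyl, the isopropyl group on the face of H-5, and the C4 hydroxyl is cis to H-5. The sensitive groups are a hindered tertiary aryl ester 1,3 to the free C4 hydroxyl (a base can shift the acyl group to the less hindered oxygen), a γ-hydroxy enone (prone to base-induced isomerisation and elimination) and a free phenol. The difficulty is the cluster C5/C6/C9 of branched and fully substituted carbons at the ring fusion, the acylation of a tertiary alcohol, and a trans-fused seven-membered ring that must carry its enone in one regiochemistry only. The strategy rests on C11: this carbonyl sits between the sp2 carbon C2 and the methylene C10, which hangs on the quaternary C6 and so has no β-hydrogen. A ketone flanked by an alkenyl carbon and a β-hydrogen-free alkyl carbon is what a palladium-catalysed three-component coupling with carbon monoxide delivers, so C11 can enter as a gas in the ring-closing event and all stereocentres can be set beforehand on a monocyclic cyclopentane.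

## Retrosynthetic reasoning

Target 29 is traced to its bis-silyl ether 28 by cutting the two O–Si bonds. Both hydroxyls must be masked during the organometallic ring closure, and one fluoride treatment under non-basic conditions frees them without triggering the 1,3-acyl shift.

In 28 the bonds C10–C11 and C11–C2 are cut together. This removes the seven-membered ring and one carbon and leads to the alkylzinc iodide 26 and carbon monoxide 27. The cut is made here because C11 is the only ring carbon whose two neighbours match a carbonylative coupling: an alkenyl bromide carbon (C2) and an alkylmetal carbon that cannot undergo β-hydride elimination (C10). The forward reaction has to insert 27 before C10 is transferred to palladium, keep the Z geometry of C2=C3, and close the ring in preference to oligomerisation.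

The C10–Zn bond of 26 is traced to the C10–I bond of 25, this to the primary alcohol 24, and 24 to its 4-methoxybenzyl ether 23. These are heteroatom exchanges at one carbon. The benzylic ether is chosen because its removal is oxidative and therefore orthogonal to the two silyl ethers, the ester and the alkenyl bromide.

The ester C–O bond of 23 is cut to give tertiary alcohol 17 and acid chloride 21, which comes from 4-hydroxybenzoic acid 18 through the silyl-protected acid 20. The acylation is placed before C10 is unmasked, so that the alkoxide of 17 is the only nucleophile present.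

The C9–isopropyl bond of 17 is cut to give ketone 16. Addition of an isopropyl nucleophile to the cyclopentanone from the face opposite the C5 side chain gives the required cis relationship of the C9 oxygen and the C4 arm.

The C4–C5 bond of 16 (through its free alcohol 15) is cut as an aldol bond to give silyl enol ether 12 and the Z bromo-enal 10. This cut supplies C2, C3 and C4 at their final oxidation pattern and sets C4 and C5 in one step. The forward reaction needs the enolate on the hindered side (C9=C5), which deprotonation of a ketone would not give.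

The C6–CH3 bond of 12 is cut to give enone 6. An asymmetric conjugate addition of a methyl nucleophile creates the quaternary centre and at the same time the regiodefined enolate, which is stored as 12.

Enone 6 is cut at C6–C10 into the alkoxymethyl stannane 2 (from 1) and the vinylogous ester 3. Aldehyde 10 goes back through allylic alcohol 9 to but-2-yn-1-ol 7, where the Z geometry is set by a directed hydrometalation.

## Alternatives that were turned down

Alternative 1: The C6–CH3 and C4–C5 bonds are formed in one flask. An organoaluminium methyl donor adds to C6 of 3-(prop-2-en-1-yl)cyclopent-2-en-1-one A1 under a chiral copper catalyst, and the aluminium enolate is trapped by (2Z)-3-iodobut-2-enal A2 to give aldol A3.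
- For: three stereocentres and two C–C bonds are made in a single operation. The allyl arm brings C10 and C11 as carbon, so no toxic gas and no competition between carbonylation and direct coupling arise.
- Against: no ring is closed. The seven-membered ring would still need oxidative cleavage of the terminal alkene next to an iodoalkene, a C11–C2 closure onto the resulting aldehyde and a reoxidation, creating a C11 stereocentre only to destroy it. The iodoalkene is also more prone than a bromide to halogen–metal exchange when the isopropyl group is added at C9. The face selection at C5 rests on the same methyl-versus-CH2R difference as in the chosen route.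
- Comparison: as a way to set C4, C5 and C6 it is at least as good as steps 5 and 6 and more convergent; the chosen route uses the same logic in two flasks to have a defined zinc enolate. What the chosen strategy adds is the ring closure itself, with C11 delivered at the ketone oxidation level.

Alternative 2: C5–C6 and C2–C3 are cut together, opening both rings to a chain derived from (S)-terpinen-4-ol A4. Forward, an oxyallyl cation generated beside a tethered 2-siloxydiene undergoes an intramolecular (4+3) cycloaddition to give, after equilibration at C5, hydroazulenone A5.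
- For: both rings and two C–C bonds form in one step, and C9 with its oxygen and isopropyl group comes from the chiral pool in the right configuration. On step count to the bicyclic skeleton and on C9 it is stronger than the chosen route, which must add a bulky nucleophile to a hindered ketone and then acylate.
- Against: the cycloaddition has to build the quaternary C6 at the more substituted diene terminus and relay configuration from the remote C9 to C5 and C6 through a flexible tether. A5 then carries the wrong oxidation pattern: a ketone at C4 that must be reduced face-selectively, a latent second ketone at C11, and a saturated C2–C3 bond that must be dehydrogenated regioselectively within a 1,4-dicarbonyl array.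
- Comparison: the chosen strategy closes the ring with every heteroatom already at its final oxidation level and no late differentiation of two ketones.

Alternative 3: C5–C9 is cut. An α-diazo ketone A6 on a preformed cycloheptanone gives, with a dirhodium tetracarboxylate catalyst, a C5 carbenoid that inserts into the silyloxy-bearing C9–H bond to close the cyclopentane as A7.
- For: the C–H bond is activated by the adjacent oxygen, 1,5-insertion is the favoured mode, and insertion proceeds with retention, so C9 derives from an easily made secondary carbinol. On C9 it is stronger than the chosen route.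
- Against: A7 has C10, C11, C2 and C3 as unfunctionalised methylenes. The C11 ketone, the C2=C3 alkene and the C2 methyl group would have to be installed on carbons remote from the single C4 ketone, which cannot be done selectively in few steps. The insertion must also give the trans ring fusion and avoid the isopropyl methine and the C7 hydrogens, and A6 itself needs an asymmetric synthesis of its quaternary C6.
- Comparison: the chosen strategy brings C2–C4 in as a four-carbon aldehyde with the substitution pattern in place and leaves only the carbonyl carbon to be added.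

Key step: step 15

Assumption: the sense of induction of the copper–phosphoramidite catalyst in step 5 is not deduced here; the ligand enantiomer is to be chosen so that 12 has the (3S) configuration shown.

Remark: the descriptor at C4 is R in all bromoalkene intermediates and S in 28 and 29, and that at C6 changes from S to R on ring closure. Only substituent priorities change; no centre is inverted.

Step 1
Reactants: 1 (tributylstannyl)methanol
Product: 2 tributyl{[(4-methoxyphenyl)methoxy]methyl}stannane
Conditions: NaH, THF/DMF, 0 °C; 4-methoxybenzyl chloride, Bu4NI (cat.), 0 °C → rt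
Reagents that add atoms: 4-methoxybenzyl chloride, COc1ccc(CCl)cc1
Why: Williamson etherification of the stannylmethanol alkoxide with a benzylic chloride; the C–Sn bond is inert to NaH and to the alkoxide.

Step 2
Reactants: 2 tributyl{[(4-methoxyphenyl)methoxy]methyl}stannane; 3 3-ethoxycyclopent-2-en-1-one
Product: 6 3-{[(4-methoxyphenyl)methoxy]methyl}cyclopent-2-en-1-one, via alkoxymethyllithium 4 (not isolated), via lithium alkoxide adduct 5 (not isolated)
Conditions: n-BuLi, THF, −78 °C; 3, −78 → −20 °C; 1 M HCl, rt
Reagents that add atoms: water, O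
Why: Tin–lithium exchange gives the α-alkoxymethyllithium, which adds 1,2 to the vinylogous ester; acid then hydrolyses the enol ether with loss of water and ethanol (Stork–Danheiser carbonyl transposition), placing the future C10 arm on the β-carbon of the new enone.

Step 3
Reactants: 7 but-2-yn-1-ol
Product: 9 (2Z)-3-bromobut-2-en-1-ol, via cyclic alkenylaluminate 8 (not isolated)
Conditions: NaAlH2(OCH2CH2OMe)2, THF, 0 °C → rt; NBS, −78 → 0 °C
Reagents that add atoms: N-bromosuccinimide, O=C1CCC(=O)N1Br
Why: Alkoxide-directed trans-hydroalumination places aluminium on the methyl-bearing carbon within a five-membered aluminate, necessarily cis to the CH2O group; bromination of the C–Al bond with retention should give the Z bromide only.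

Step 4
Reactants: 9 (2Z)-3-bromobut-2-en-1-ol
Product: 10 (2Z)-3-bromobut-2-enal
Conditions: MnO2, CH2Cl2, rt; used directly as a solution
Reagents that add atoms: none
Why: MnO2 oxidises allylic alcohols selectively under neutral conditions that should not isomerise the Z alkene; the volatile aldehyde is not stored.

Step 5
Reactants: 6 3-{[(4-methoxyphenyl)methoxy]methyl}cyclopent-2-en-1-one
Product: 12 triethyl{[(3S)-3-{[(4-methoxyphenyl)methoxy]methyl}-3-methylcyclopent-1-en-1-yl]oxy}silane, via dimethylaluminium enolate 11 (not isolated)
Conditions: Me3Al, copper thiophene-2-carboxylate (5 mol%), BINOL-derived bis(1-phenylethyl)amine phosphoramidite (10 mol%), Et2O, −30 °C; TESOTf, −78 → 0 °C; Et3N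
Reagents that add atoms: trimethylaluminium, C[Al](C)C; triethylsilyl trifluoromethanesulfonate, CC[Si](CC)(CC)OS(=O)(=O)C(F)(F)F
Why: Copper-catalysed asymmetric conjugate addition of a trialkylaluminium to a β-substituted cyclopentenone forms the C6 quaternary centre, the chiral ligand selecting the enone face; O-silylation of the aluminium enolate stores the C9=C5 enolate regiochemistry, which deprotonation of the ketone would not give.

Step 6
Reactants: 12 triethyl{[(3S)-3-{[(4-methoxyphenyl)methoxy]methyl}-3-methylcyclopent-1-en-1-yl]oxy}silane; 10 (2Z)-3-bromobut-2-enal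
Product: 15 (2S,3S)-2-[(1R,2Z)-3-bromo-1-hydroxybut-2-en-1-yl]-3-{[(4-methoxyphenyl)methoxy]methyl}-3-methylcyclopentan-1-one, via lithium enolate 13 (not isolated), via chlorozinc enolate 14 (not isolated)
Conditions: MeLi, THF, 0 °C → rt; ZnCl2, −78 °C; 10, −78 °C; aq. NH4Cl
Reagents that add atoms: none
Why: MeLi cleaves the O–Si bond to the regiodefined enolate, and the zinc enolate reacts through a Zimmerman–Traxler chair in which the ring (E)-enolate and an equatorial aldehyde substituent give the anti aldol, setting C4 relative to C5. The aldehyde is expected to approach C5 on the face of the C6 methyl group, away from the larger alkoxymethyl arm, which sets C5 relative to C6 and puts the two future ring arms trans.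

Step 7
Reactants: 15 (2S,3S)-2-[(1R,2Z)-3-bromo-1-hydroxybut-2-en-1-yl]-3-{[(4-methoxyphenyl)methoxy]methyl}-3-methylcyclopentan-1-one
Product: 16 (2S,3S)-2-[(1R,2Z)-3-bromo-1-{[tert-butyl(dimethyl)silyl]oxy}but-2-en-1-yl]-3-{[(4-methoxyphenyl)methoxy]methyl}-3-methylcyclopentan-1-one
Conditions: TBSOTf, 2,6-lutidine, CH2Cl2, −78 → 0 °C
Reagents that add atoms: tert-butyldimethylsilyl trifluoromethanesulfonate, CC(C)(C)[Si](C)(C)OS(=O)(=O)C(F)(F)F
Why: Silylation of a hindered secondary alcohol with the silyl triflate and a weak hindered base; it blocks retro-aldol cleavage and removes the acidic proton before the organometallic steps without epimerising C5.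

Step 8
Reactants: 16 (2S,3S)-2-[(1R,2Z)-3-bromo-1-{[tert-butyl(dimethyl)silyl]oxy}but-2-en-1-yl]-3-{[(4-methoxyphenyl)methoxy]methyl}-3-methylcyclopentan-1-one
Product: 17 (1R,2S,3S)-2-[(1R,2Z)-3-bromo-1-{[tert-butyl(dimethyl)silyl]oxy}but-2-en-1-yl]-3-{[(4-methoxyphenyl)methoxy]methyl}-3-methyl-1-(propan-2-yl)cyclopentan-1-ol
Conditions: iPrMgCl, CeCl3 (anhydrous), THF, −78 °C; aq. NH4Cl
Reagents that add atoms: isopropylmagnesium chloride, CC(C)[Mg]Cl
Why: The organocerium reagent (Imamoto conditions) is weakly basic, which should suppress enolisation and β-hydride reduction of the α-branched ketone, and it does not exchange with the alkenyl bromide at −78 °C. The nucleophile enters anti to the bulky C5 side chain, so the C9 oxygen ends up cis to the C4 arm and C9 is set.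

Step 9
Reactants: 18 4-hydroxybenzoic acid
Product: 20 4-{[tert-butyl(dimethyl)silyl]oxy}benzoic acid, via silyl ester 19 (not isolated)
Conditions: TBSCl, imidazole, DMF, rt; AcOH/THF/H2O, rt
Reagents that add atoms: tert-butyldimethylsilyl chloride, CC(C)(C)[Si](C)(C)Cl
Why: Both acidic hydroxyls are silylated, and the silyl ester, far more labile than the aryl silyl ether, is then hydrolysed selectively under mild acid.

Step 10
Reactants: 20 4-{[tert-butyl(dimethyl)silyl]oxy}benzoic acid
Product: 21 4-{[tert-butyl(dimethyl)silyl]oxy}benzoyl chloride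
Conditions: (COCl)2, DMF (cat.), CH2Cl2, 0 °C → rt
Reagents that add atoms: oxalyl chloride, ClC(=O)C(=O)Cl
Why: Acid chloride formation through the catalytic Vilsmeier-type chloroiminium species; the aryl silyl ether tolerates the anhydrous HCl formed.

Step 11
Reactants: 17 (1R,2S,3S)-2-[(1R,2Z)-3-bromo-1-{[tert-butyl(dimethyl)silyl]oxy}but-2-en-1-yl]-3-{[(4-methoxyphenyl)methoxy]methyl}-3-methyl-1-(propan-2-yl)cyclopentan-1-ol; 21 4-{[tert-butyl(dimethyl)silyl]oxy}benzoyl chloride
Product: 23 (1R,2S,3S)-2-[(1R,2Z)-3-bromo-1-{[tert-butyl(dimethyl)silyl]oxy}but-2-en-1-yl]-3-{[(4-methoxyphenyl)methoxy]methyl}-3-methyl-1-(propan-2-yl)cyclopentyl 4-{[tert-butyl(dimethyl)silyl]oxy}benzoate, via lithium alkoxide 22 (not isolated)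
Conditions: LiHMDS, THF, −78 °C; 21, −78 °C → rt
Reagents that add atoms: none
Why: O-Acylation of a preformed lithium alkoxide with an aroyl chloride is the standard way to esterify tertiary alcohols; the amide base avoids bromine–lithium exchange, and the lithium counter-ion and low temperature should keep the C4 silyl group from migrating to the C9 oxygen.

Step 12
Reactants: 23 (1R,2S,3S)-2-[(1R,2Z)-3-bromo-1-{[tert-butyl(dimethyl)silyl]oxy}but-2-en-1-yl]-3-{[(4-methoxyphenyl)methoxy]methyl}-3-methyl-1-(propan-2-yl)cyclopentyl 4-{[tert-butyl(dimethyl)silyl]oxy}benzoate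
Product: 24 (1R,2S,3S)-2-[(1R,2Z)-3-bromo-1-{[tert-butyl(dimethyl)silyl]oxy}but-2-en-1-yl]-3-(hydroxymethyl)-3-methyl-1-(propan-2-yl)cyclopentyl 4-{[tert-butyl(dimethyl)silyl]oxy}benzoate
Conditions: DDQ, CH2Cl2/pH 7 buffer, 0 °C → rt
Reagents that add atoms: none
Why: Oxidative cleavage of the 4-methoxybenzyl ether (hydride abstraction from the electron-rich benzylic position, then hydrolysis); silyl ethers, the electron-poor benzoate and the bromoalkene are not oxidised, and the trans, 1,4-related ester cannot migrate to the new primary alcohol.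

Step 13
Reactants: 24 (1R,2S,3S)-2-[(1R,2Z)-3-bromo-1-{[tert-butyl(dimethyl)silyl]oxy}but-2-en-1-yl]-3-(hydroxymethyl)-3-methyl-1-(propan-2-yl)cyclopentyl 4-{[tert-butyl(dimethyl)silyl]oxy}benzoate
Product: 25 (1R,2S,3S)-2-[(1R,2Z)-3-bromo-1-{[tert-butyl(dimethyl)silyl]oxy}but-2-en-1-yl]-3-(iodomethyl)-3-methyl-1-(propan-2-yl)cyclopentyl 4-{[tert-butyl(dimethyl)silyl]oxy}benzoate
Conditions: I2, PPh3, imidazole, toluene, 70 °C
Reagents that add atoms: iodine, II
Why: Appel-type iodination (Garegg–Samuelsson conditions): the alkoxyphosphonium ion is displaced by iodide; the neopentyl-type position needs heating but cannot eliminate, and the imidazole buffer protects the silyl ethers.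

Step 14
Reactants: 25 (1R,2S,3S)-2-[(1R,2Z)-3-bromo-1-{[tert-butyl(dimethyl)silyl]oxy}but-2-en-1-yl]-3-(iodomethyl)-3-methyl-1-(propan-2-yl)cyclopentyl 4-{[tert-butyl(dimethyl)silyl]oxy}benzoate
Product: 26 {[(1S,2S,3R)-2-[(1R,2Z)-3-bromo-1-{[tert-butyl(dimethyl)silyl]oxy}but-2-en-1-yl]-3-[(4-{[tert-butyl(dimethyl)silyl]oxy}benzoyl)oxy]-1-methyl-3-(propan-2-yl)cyclopentyl]methyl}(iodo)zinc, kept as a THF solution
Conditions: Zn dust (activated with BrCH2CH2Br and Me3SiCl), LiCl, THF, 40 °C
Reagents that add atoms: zinc, [Zn]
Why: Direct insertion of activated zinc into a primary C–I bond, accelerated by LiCl; the ester, silyl ethers and alkenyl bromide are tolerated, and a radical 5-exo closure of C10 onto C3 is disfavoured because the trans-disposed arms would give a trans-fused bicyclo[3.3.0]octane.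

Step 15
Reactants: 26 {[(1S,2S,3R)-2-[(1R,2Z)-3-bromo-1-{[tert-butyl(dimethyl)silyl]oxy}but-2-en-1-yl]-3-[(4-{[tert-butyl(dimethyl)silyl]oxy}benzoyl)oxy]-1-methyl-3-(propan-2-yl)cyclopentyl]methyl}(iodo)zinc; 27 carbon monoxide
Product: 28 (3R,3aS,4S,8aR)-4-{[tert-butyl(dimethyl)silyl]oxy}-6,8a-dimethyl-7-oxo-3-(propan-2-yl)-1,2,3,3a,4,7,8,8a-octahydroazulen-3-yl 4-{[tert-butyl(dimethyl)silyl]oxy}benzoate
Conditions: Pd(PPh3)4 (10 mol%), CO (3 bar), THF, 50 °C, slow addition of 26 to about 0.005 M
Reagents that add atoms: none
Why: Proposed new method: the step extends the intermolecular palladium-catalysed carbonylative Negishi ketone synthesis (alkylzinc halide, alkenyl or aryl halide and CO) and the carbonylative Stille macrocyclisations of alkenyl halides to a seven-membered ring closure with a tethered alkylzinc. Zerovalent palladium adds to the C2–Br bond with retention of the Z geometry, CO inserts into the alkenyl–palladium bond to give the C11 acyl complex, the C10 zinc centre transmetalates intramolecularly, and reductive elimination from the eight-membered palladacycle (Pd, C11, C2, C3, C4, C5, C6, C10) forms C10–C11. The cycloheptenone is thus closed by acyl–alkyl coupling, C11–C2 arising in the insertion and C10–C11 in the ring-closing elimination. No stereocentre is created; C4, C5, C6 and C9 are spectators. Two selectivities are needed: CO insertion must precede transmetalation, because direct coupling of C10 with C2 would give a six-membered ring, and ring closure must outrun intermolecular coupling. CO pressure and the slow transmetalation of an alkylzinc iodide in THF without polar cosolvent serve the first, slow addition at high dilution the second. The substrate helps: C10 has no β-hydrogen, so the alkyl(acyl)palladium intermediate cannot β-eliminate, the Z alkene holds C2 on the side of C5, and the trans arms on the cyclopentane correspond to the trans ring fusion.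

Step 16
Reactants: 28 (3R,3aS,4S,8aR)-4-{[tert-butyl(dimethyl)silyl]oxy}-6,8a-dimethyl-7-oxo-3-(propan-2-yl)-1,2,3,3a,4,7,8,8a-octahydroazulen-3-yl 4-{[tert-butyl(dimethyl)silyl]oxy}benzoate
Product: 29 (3R,3aS,4S,8aR)-4-hydroxy-6,8a-dimethyl-7-oxo-3-(propan-2-yl)-1,2,3,3a,4,7,8,8a-octahydroazulen-3-yl 4-hydroxybenzoate
Conditions: HF·pyridine, pyridine, THF, 0 °C → rt
Reagents that add atoms: none
Why: Pyridine-buffered HF cleaves the aryl and the secondary alkyl silyl ethers without generating an alkoxide, which should avoid the 1,3-acyl shift from the C9 to the C4 oxygen and base-induced isomerisation of the γ-hydroxy enone.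

Compound list

1 | (tributylstannyl)methanol | CCCC[Sn](CCCC)(CCCC)CO | starting material
2 | tributyl{[(4-methoxyphenyl)methoxy]methyl}stannane | CCCC[Sn](CCCC)(CCCC)COCc1ccc(OC)cc1 | intermediate
3 | 3-ethoxycyclopent-2-en-1-one | CCOC1=CC(=O)CC1 | starting material
4 | {[(4-methoxyphenyl)methoxy]methyl}lithium | [Li]COCc1ccc(OC)cc1 | intermediate
5 | lithium 3-ethoxy-1-{[(4-methoxyphenyl)methoxy]methyl}cyclopent-2-en-1-olate (racemic) | CCOC1=CC(O[Li])(COCc2ccc(OC)cc2)CC1 | intermediate
6 | 3-{[(4-methoxyphenyl)methoxy]methyl}cyclopent-2-en-1-one | O=C1C=C(COCc2ccc(OC)cc2)CC1 | intermediate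
7 | but-2-yn-1-ol | CC#CCO | starting material
8 | sodium cyclic alkenylaluminate (five-membered O–Al–C=C–C ring, Al on the methyl-bearing carbon, two 2-methoxyethoxy ligands) | CC1=CCO[Al-]1(OCCOC)OCCOC.[Na+] | intermediate
9 | (2Z)-3-bromobut-2-en-1-ol | Br/C(C)=C\CO | intermediate
10 | (2Z)-3-bromobut-2-enal | Br/C(C)=C\C=O | intermediate
11 | dimethylaluminium (3S)-3-{[(4-methoxyphenyl)methoxy]methyl}-3-methylcyclopent-1-en-1-olate | C[Al](C)OC1=C[C@@](C)(COCc2ccc(OC)cc2)CC1 | intermediate
12 | triethyl{[(3S)-3-{[(4-methoxyphenyl)methoxy]methyl}-3-methylcyclopent-1-en-1-yl]oxy}silane | CC[Si](CC)(CC)OC1=C[C@@](C)(COCc2ccc(OC)cc2)CC1 | intermediate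
13 | lithium (3S)-3-{[(4-methoxyphenyl)methoxy]methyl}-3-methylcyclopent-1-en-1-olate | [Li]OC1=C[C@@](C)(COCc2ccc(OC)cc2)CC1 | intermediate
14 | chlorozinc (3S)-3-{[(4-methoxyphenyl)methoxy]methyl}-3-methylcyclopent-1-en-1-olate | Cl[Zn]OC1=C[C@@](C)(COCc2ccc(OC)cc2)CC1 | intermediate
15 | (2S,3S)-2-[(1R,2Z)-3-bromo-1-hydroxybut-2-en-1-yl]-3-{[(4-methoxyphenyl)methoxy]methyl}-3-methylcyclopentan-1-one | Br/C(C)=C\[C@H](O)[C@@H]1[C@](C)(CCC1=O)COCc1ccc(OC)cc1 | intermediate
16 | (2S,3S)-2-[(1R,2Z)-3-bromo-1-{[tert-butyl(dimethyl)silyl]oxy}but-2-en-1-yl]-3-{[(4-methoxyphenyl)methoxy]methyl}-3-methylcyclopentan-1-one | Br/C(C)=C\[C@H](O[Si](C)(C)C(C)(C)C)[C@@H]1[C@](C)(CCC1=O)COCc1ccc(OC)cc1 | intermediate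
17 | (1R,2S,3S)-2-[(1R,2Z)-3-bromo-1-{[tert-butyl(dimethyl)silyl]oxy}but-2-en-1-yl]-3-{[(4-methoxyphenyl)methoxy]methyl}-3-methyl-1-(propan-2-yl)cyclopentan-1-ol | Br/C(C)=C\[C@H](O[Si](C)(C)C(C)(C)C)[C@@H]1[C@](C)(CC[C@@]1(O)C(C)C)COCc1ccc(OC)cc1 | intermediate
18 | 4-hydroxybenzoic acid | OC(=O)c1ccc(O)cc1 | starting material
19 | tert-butyl(dimethyl)silyl 4-{[tert-butyl(dimethyl)silyl]oxy}benzoate | CC(C)(C)[Si](C)(C)OC(=O)c1ccc(O[Si](C)(C)C(C)(C)C)cc1 | intermediate
20 | 4-{[tert-butyl(dimethyl)silyl]oxy}benzoic acid | OC(=O)c1ccc(O[Si](C)(C)C(C)(C)C)cc1 | intermediate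
21 | 4-{[tert-butyl(dimethyl)silyl]oxy}benzoyl chloride | ClC(=O)c1ccc(O[Si](C)(C)C(C)(C)C)cc1 | intermediate
22 | lithium alkoxide of 17 (O–Li at C9) | Br/C(C)=C\[C@H](O[Si](C)(C)C(C)(C)C)[C@@H]1[C@](C)(CC[C@@]1(O[Li])C(C)C)COCc1ccc(OC)cc1 | intermediate
23 | (1R,2S,3S)-2-[(1R,2Z)-3-bromo-1-{[tert-butyl(dimethyl)silyl]oxy}but-2-en-1-yl]-3-{[(4-methoxyphenyl)methoxy]methyl}-3-methyl-1-(propan-2-yl)cyclopentyl 4-{[tert-butyl(dimethyl)silyl]oxy}benzoate | Br/C(C)=C\[C@H](O[Si](C)(C)C(C)(C)C)[C@@H]1[C@](C)(CC[C@@]1(OC(=O)c1ccc(O[Si](C)(C)C(C)(C)C)cc1)C(C)C)COCc1ccc(OC)cc1 | intermediate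
24 | (1R,2S,3S)-2-[(1R,2Z)-3-bromo-1-{[tert-butyl(dimethyl)silyl]oxy}but-2-en-1-yl]-3-(hydroxymethyl)-3-methyl-1-(propan-2-yl)cyclopentyl 4-{[tert-butyl(dimethyl)silyl]oxy}benzoate | Br/C(C)=C\[C@H](O[Si](C)(C)C(C)(C)C)[C@@H]1[C@](C)(CC[C@@]1(OC(=O)c1ccc(O[Si](C)(C)C(C)(C)C)cc1)C(C)C)CO | intermediate
25 | (1R,2S,3S)-2-[(1R,2Z)-3-bromo-1-{[tert-butyl(dimethyl)silyl]oxy}but-2-en-1-yl]-3-(iodomethyl)-3-methyl-1-(propan-2-yl)cyclopentyl 4-{[tert-butyl(dimethyl)silyl]oxy}benzoate | Br/C(C)=C\[C@H](O[Si](C)(C)C(C)(C)C)[C@@H]1[C@](C)(CC[C@@]1(OC(=O)c1ccc(O[Si](C)(C)C(C)(C)C)cc1)C(C)C)CI | intermediate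
26 | {[(1S,2S,3R)-2-[(1R,2Z)-3-bromo-1-{[tert-butyl(dimethyl)silyl]oxy}but-2-en-1-yl]-3-[(4-{[tert-butyl(dimethyl)silyl]oxy}benzoyl)oxy]-1-methyl-3-(propan-2-yl)cyclopentyl]methyl}(iodo)zinc | Br/C(C)=C\[C@H](O[Si](C)(C)C(C)(C)C)[C@@H]1[C@](C)(CC[C@@]1(OC(=O)c1ccc(O[Si](C)(C)C(C)(C)C)cc1)C(C)C)C[Zn]I | intermediate
27 | carbon monoxide | [C-]#[O+] | starting material
28 | (3R,3aS,4S,8aR)-4-{[tert-butyl(dimethyl)silyl]oxy}-6,8a-dimethyl-7-oxo-3-(propan-2-yl)-1,2,3,3a,4,7,8,8a-octahydroazulen-3-yl 4-{[tert-butyl(dimethyl)silyl]oxy}benzoate | CC1=C[C@H](O[Si](C)(C)C(C)(C)C)[C@@H]2[C@](C)(CC[C@@]2(OC(=O)c2ccc(O[Si](C)(C)C(C)(C)C)cc2)C(C)C)CC1=O | intermediate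
29 | (3R,3aS,4S,8aR)-4-hydroxy-6,8a-dimethyl-7-oxo-3-(propan-2-yl)-1,2,3,3a,4,7,8,8a-octahydroazulen-3-yl 4-hydroxybenzoate | CC1=C[C@H](O)[C@@H]2[C@](C)(CC[C@@]2(OC(=O)c2ccc(O)cc2)C(C)C)CC1=O | target

Step count and risks

Total: 16 steps. Longest linear sequence: 12 steps (1, 2, 5, 6, 7, 8, 11, 12, 13, 14, 15, 16). Steps 3–4 and 9–10 are side branches.

Least certain steps:

- **Step 15 (key step, proposed new method).** Most likely failure: transmetalation of C10 to the alkenylpalladium before CO insertion, giving direct C10–C2 coupling and a six-membered ring. Oligomerisation by intermolecular coupling, protonation of the C10–Zn bond and loss of the Z geometry at the acylpalladium stage are further risks. Fallback by known chemistry, from 24 back to 28: 24 is oxidised with Dess–Martin periodinane to the C10 aldehyde F1. A Wittig reaction with methoxymethylenetriphenylphosphorane gives the methyl enol ether F2, and hydrolysis with Hg(OAc)2 in aqueous THF gives the homologated aldehyde F3, in which C11 is present as the formyl carbon. An intramolecular Nozaki–Hiyama–Kishi reaction (CrCl2, catalytic NiCl2, DMSO, high dilution) closes C11–C2 to the cyclic allylic alcohol F4, whose oxidation with Dess–Martin periodinane gives 28.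

- **Step 6.** Poor facial selectivity at C5 is the main risk: the methyl and alkoxymethyl groups on C6 differ only beyond the first atom, and the arm can turn its oxygen away from the incoming aldehyde. Incomplete anti selectivity at C4 and retro-aldol cleavage on work-up are also possible. Fallback, from 12 back to 15: the aldol is run under reagent control, with 12 and 10 combined under SiCl4 and a chiral binaphthyldiamine-derived bisphosphoramide. The catalyst fixes the aldehyde face (C4) and the anti topicity of the open transition state then fixes the enol ether face (C5), independently of the weak bias from C6. Aqueous work-up of the trichlorosilyl aldolate F8 gives 15.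

- **Step 5.** Insufficient enantioselectivity with the oxygen-bearing β-substituent, or incomplete O-silylation of the aluminium enolate, with loss of the enolate regiochemistry through protonation. Fallback, from 6 back to 15: the methyl group is brought in as MeMgBr under Cu(OTf)2 and a chiral imidazolinium-derived carbene ligand. The bromomagnesium enolate F7 is transmetalated with ZnCl2 to 14 in the same flask and treated with 10, so that no silyl enol ether relay is needed.

- **Step 8.** Enolisation of the hindered ketone (with epimerisation at C5 or β-elimination of the silyloxy group), reduction by β-hydride transfer from the isopropyl reagent, or attack on the wrong face. Fallback, from 16 back to 17: isopropenylmagnesium bromide premixed with CeCl3 is added instead; it is smaller, sp2-hybridised and cannot deliver a β-hydride. This gives the isopropenyl carbinol F5, whose 1,1-disubstituted alkene is saturated with diimide (2-nitrobenzenesulfonyl hydrazide, Et3N), leaving the trisubstituted bromoalkene untouched.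

- **Step 11.** Slow acylation of the crowded tertiary alkoxide, migration of the C4 silyl group to the C9 alkoxide, or attack of the alkoxide on the aryl silyl ether. Fallback, from 17 and 20 back to 23: the electrophile is activated instead of the nucleophile. Acid 20 is dehydrated with DCC to its anhydride F6, and 17 is acylated with F6 under Sc(OTf)3 catalysis in MeCN at −20 °C, so that no alkoxide is formed.

Further compounds

F1 | step 15 | (1R,2S,3S)-2-[(1R,2Z)-3-bromo-1-{[tert-butyl(dimethyl)silyl]oxy}but-2-en-1-yl]-3-formyl-3-methyl-1-(propan-2-yl)cyclopentyl 4-{[tert-butyl(dimethyl)silyl]oxy}benzoate (C10 aldehyde of 24) | Br/C(C)=C\[C@H](O[Si](C)(C)C(C)(C)C)[C@@H]1[C@](C)(CC[C@@]1(OC(=O)c1ccc(O[Si](C)(C)C(C)(C)C)cc1)C(C)C)C=O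
F2 | step 15 | methyl enol ether: 24 with the hydroxymethyl group replaced by 2-methoxyethenyl (E/Z mixture, other centres unchanged) | Br/C(C)=C\[C@H](O[Si](C)(C)C(C)(C)C)[C@@H]1[C@](C)(CC[C@@]1(OC(=O)c1ccc(O[Si](C)(C)C(C)(C)C)cc1)C(C)C)C=COC
F3 | step 15 | homologated aldehyde: 24 with the hydroxymethyl group replaced by 2-oxoethyl (C10H2–C11HO, other centres unchanged) | Br/C(C)=C\[C@H](O[Si](C)(C)C(C)(C)C)[C@@H]1[C@](C)(CC[C@@]1(OC(=O)c1ccc(O[Si](C)(C)C(C)(C)C)cc1)C(C)C)CC=O
F4 | step 15 | C11 alcohol of 28 (7-hydroxy in place of 7-oxo, both C11 epimers) | CC1=C[C@H](O[Si](C)(C)C(C)(C)C)[C@@H]2[C@](C)(CC[C@@]2(OC(=O)c2ccc(O[Si](C)(C)C(C)(C)C)cc2)C(C)C)CC1O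
F5 | step 8 | isopropenyl analogue of 17 (prop-1-en-2-yl in place of propan-2-yl at C9, same spatial arrangement) | Br/C(C)=C\[C@H](O[Si](C)(C)C(C)(C)C)[C@@H]1[C@](C)(CC[C@@]1(O)C(C)=C)COCc1ccc(OC)cc1
F6 | step 11 | 4-{[tert-butyl(dimethyl)silyl]oxy}benzoic anhydride | CC(C)(C)[Si](C)(C)Oc1ccc(cc1)C(=O)OC(=O)c1ccc(O[Si](C)(C)C(C)(C)C)cc1
F7 | step 5 | bromomagnesium (3S)-3-{[(4-methoxyphenyl)methoxy]methyl}-3-methylcyclopent-1-en-1-olate | Br[Mg]OC1=C[C@@](C)(COCc2ccc(OC)cc2)CC1
F8 | step 6 | trichlorosilyl ether of 15 (O–SiCl3 at C4) | Br/C(C)=C\[C@H](O[Si](Cl)(Cl)Cl)[C@@H]1[C@](C)(CCC1=O)COCc1ccc(OC)cc1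
A1 | alternative 1 | 3-(prop-2-en-1-yl)cyclopent-2-en-1-one | C=CCC1=CC(=O)CC1
A2 | alternative 1 | (2Z)-3-iodobut-2-enal | I/C(C)=C\C=O
A3 | alternative 1 | (2S,3R)-2-[(1R,2Z)-1-hydroxy-3-iodobut-2-en-1-yl]-3-methyl-3-(prop-2-en-1-yl)cyclopentan-1-one | I/C(C)=C\[C@H](O)[C@@H]1[C@](C)(CCC1=O)CC=C
A4 | alternative 2 | (S)-terpinen-4-ol, (1S)-4-methyl-1-(propan-2-yl)cyclohex-3-en-1-ol | CC1=CC[C@](O)(C(C)C)CC1
A5 | alternative 2 | trans-fused hydroazulen-4-one with methyl groups on C2 and C6, isopropyl and triethylsilyloxy groups on C9 and a C10=C11 triisopropylsilyl enol ether (route numbering, configuration as in the SMILES) | C[C@@H]1CC(=O)[C@@H]2[C@](C)(CC[C@@]2(O[Si](CC)(CC)CC)C(C)C)C=C1O[Si](C(C)C)(C(C)C)C(C)C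
A6 | alternative 3 | 2-diazocycloheptan-1-one carrying on C3 (route C6) a methyl group and a 3-{[tert-butyl(dimethyl)silyl]oxy}-4-methylpentyl chain (configuration as in the SMILES) | [N-]=[N+]=C1C(=O)CCCC[C@@]1(C)CC[C@@H](O[Si](C)(C)C(C)(C)C)C(C)C
A7 | alternative 3 | trans-fused hydroazulen-4-one with a methyl group on C6 and isopropyl and tert-butyldimethylsilyloxy groups on C9 (route numbering, configuration as in the SMILES) | O=C1[C@@H]2[C@](C)(CC[C@@]2(O[Si](C)(C)C(C)(C)C)C(C)C)CCCC1
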